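The constants were drawn at random within sensible limits; the flask was simulated.

starting material 0.10 M; second substrate 1.00 equiv; solid reagent 1.50 equiv; protic impurity 5.00 mM; free catalyst 0.1 mol%; time 4.0 h
1. the target standing at 4.0 h, as a percentage of the starting material charged
2. concentration of partner in solution at 1.0 h, in percent of saturation
3. the change that raises the amount of target at 4.0 h, in percent of the starting material charged most ("none" if none brings more than 2 percentage points) (midnight / winter / noon / none)
4. amount of target at 4.0 h, in percent of the starting material charged, after winter
- midnight: doubling the dissolution coefficient of step 1, all else as stated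
- winter: doubling the solubility in step 1, all else as stated
- noon: doubling the amount of free catalyst, all else as stated
- solid reagent is a solid; its amount is given per volume of the solution
- at the start none of the solid reagent is in solution
- run time (flask): 4.0 h

    solid reagent ⇌ partner, rate k1*(cs1 - [partner]) while solid is left; crystals form when [partner] > cs1 (cs1 = 0.068 M, k1 = 0.126 min⁻¹)
    starting material + free catalyst ⇌ catalyst intermediate A (K2 = 883 L mol⁻¹, k2 = 41.5 L mol⁻¹ min⁻¹)
    second substrate + free catalyst ⇌ catalyst intermediate B (K3 = 4.06 L mol⁻¹, k3 = 113 L mol⁻¹ min⁻¹)
    partner + catalyst intermediate A → free catalyst + target (k4 = 22.3 L mol⁻¹ min⁻¹)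
    partner → decomposed reagent (k5 = 0.00260 min⁻¹)
    partner + catalyst intermediate B → free catalyst + second product (k6 = 103 L mol⁻¹ min⁻¹)
    partner + protic impurity → quenched reagent (k7 = 10.1 L mol⁻¹ min⁻¹)

- Settle the next run by reckoning this flask from both ends, early and late, and taking the smaller amount of target.
- Early end: while solid reagent feeds the solution, we take partner at saturation, 68.0% of the charge. Starting material takes up free catalyst at 4.15 min⁻¹, while catalyst intermediate A is cleared by partner at 1.52 min⁻¹ and falls back at 0.0470 min⁻¹.
- That gives 2.65 of intermediate A per free catalyst. The same balance with one equivalent of second substrate gives 0.324 of intermediate B, so A, the resting state, holds 66.7% of the catalyst, and B holds 8.15%.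
- Loading times that share of A times its clearing rate gives 0.0607 h⁻¹: the catalyst line, the fraction of the charge made into target per hour at saturation. Over 4.0 h it reaches 24.3%.
- Late end: partner also leaves to decomposed reagent at 0.106 h⁻¹ and to second product at 0.0343 h⁻¹. If that split held, target would receive 30.2% of the 145% of the charge left after the protic impurity, or 43.8%.
- The early figure is smaller, so we reckon catalyst as the limit on this flask at 4.0 h.
- The same total drain needs a dissolving gap that puts partner at 96.1% of saturation, so the gap midnight can act on is 3.91% of saturation.
- For noon, the early end becomes 48.6% and the late end 59.5%, and the early end stays smaller. Our choice for the next run is noon; we leave winter unreckoned.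
- The forecast gave 22%, 96%, noon and 26.5%, calling the run “limited by catalyst turnover”.
- The simulation of the flask gives 22.2% and 96.2%. Its choice is noon, with gains of 19 percentage points for noon, 4.1 points for winter and 0.59 points for midnight, and winter stands at 26.3%.

- In the flask at 0.400 h, partner goes to decomposed reagent 1.7 times as fast as to target, against 1.75 from the catalyst line and the decomposition rate at saturation. Left for 40.0 h, the flask holds 46.3% target, beside our late end of 43.8%, while at 4.0 h it holds 22.2%, beside our early end of 24.3%.
- On the neighbour flask charged with 0.4 mol% of free catalyst, the catalyst line becomes 0.243 h⁻¹, so the early end is 97.1% and the late end 72.5%, now the smaller. As computed, that neighbour flask holds 64.0% target at 4.00 h, with solid reagent at 0% and partner at 16.5% of the charge.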